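**Retrosynthetic overview**

1. Germacrane numbering is used: C1 ketone, C3 carbinol, C4=C5 Z-olefin, C6 lactone carbinol, C7 carrying C11–C13, C8 tiglate, C9/C10 diol. The enabling feature is that the C1 ketone and the oxygen-bearing C6 (allylic to C4=C5) face each other across the ten-membered ring. A C1–C6 bond folds the ring into a cis-fused octalin (ring A = C1–C6 cyclohexene, ring B = C1, C6–C10 cyclohexane) whose ring-fusion carbinol C1–OH is homoallylic to C4=C5.
2. Key disconnection: the lactone O–C6 bond is formed together with C1–C6 cleavage. A palladium-catalysed oxidative retro-allylation of octalin hydroxy acid 21 opens the bicycle to the cyclodecenone, and the carboxylate captures the π-allyl at C6. The Z-olefin and C3, C7, C8, C9, C10 are set beforehand on the octalin.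
3. Ring A: aldol addition to the C1 ketone, ring-closing metathesis (C4=C5) onto a C6 vinyl group, then chelation-controlled reduction (C3).
4. Ring B: toluene cis-dihydrodiol supplies C8 and C9; hydroxyl-directed dihydroxylation sets C10 and C1, alkoxide-directed conjugate addition sets C7, enolate vinylation sets C6.
5. Order of ring formation: ring B (chiral pool) → ring A (metathesis) → ten-membered ring and γ-lactone (key step).

Key step: step 14

Remark: β denotes the face of ring B that carries the two hydroxyl groups of 1 (the C8 and C9 oxygens of the target); α is the opposite face.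
Remark: 8 and 12 are taken as purchased reagents; 12 is the established vinyl-cation equivalent for ketone α-vinylation.

**Route**

Step 1
Reactants: 1 (1S,2R)-3-methylcyclohexa-3,5-diene-1,2-diol (toluene cis-dihydrodiol)
Product: 2 (1R,6S)-2-methyl-6-(triethylsilyloxy)cyclohexa-2,4-dien-1-ol (8-O-TES ether; 9-OH free)
Conditions: Et3SiCl (1.05 equiv), imidazole, DMF, −40 °C
Reagents that add atoms: chlorotriethylsilane, CC[Si](Cl)(CC)CC
Why: Regioselective monosilylation of a cis-dihydrodiol: the C8 hydroxyl, remote from the methyl-substituted olefin carbon, is the less hindered one, so the C9 hydroxyl stays free as directing group for step 2.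

Step 2
Reactants: 2 8-O-TES diene diol
Product: 4 ring B ene-triol (C6=C7; 1β-OH; 10β-OH and 10α-CH3; 9β-OH; 8β-OTES; all four oxygens cis), via cyclic osmate ester 3 (not isolated)
Conditions: OsO4 (1.05 equiv), TMEDA, CH2Cl2, −78 °C; then aq. Na2SO3, THF, 40 °C
Reagents that add atoms: osmium tetroxide, O=[Os](=O)(=O)=O
Why: Hydroxyl-directed dihydroxylation (OsO4·TMEDA, hydrogen-bond delivery): the free allylic C9–OH steers the reagent to the adjacent, more substituted C10=C1 olefin on the β face, setting C10 (OH β, CH3 α) and C1 cis to the C9 oxygen, while the silylated C8 oxygen cannot direct attack on C6=C7.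

Step 3
Reactants: 4 ene-triol
Product: 5 ring B enone (C1=O, C6=C7; 10β-OH, 10α-CH3; 9β-OH; 8β-OTES)
Conditions: MnO2 (excess), CH2Cl2, rt
Reagents that add atoms: none
Why: MnO2 oxidation is selective for the allylic secondary alcohol at C1; the non-allylic secondary C9–OH and the tertiary C10–OH are left.

Step 4
Reactants: 5 enone diol
Product: 6 9β,10β-bis(tert-butyldimethylsilyl) ether of 5
Conditions: TBSOTf (3 equiv), 2,6-lutidine, CH2Cl2, −78 → 0 °C
Reagents that add atoms: tert-butyldimethylsilyl triflate, CC(C)(C)[Si](C)(C)OS(=O)(=O)C(F)(F)F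
Why: Silyl triflate silylation of the secondary C9 and tertiary C10 hydroxyls; the TES ether and the enone are unaffected.

Step 5
Reactants: 6 bis-TBS, 8-O-TES enone
Product: 7 γ-hydroxy enone (C1=O, C6=C7; 8β-OH; 9β-OTBS; 10β-OTBS, 10α-CH3)
Conditions: PPTS (cat.), MeOH, 0 °C
Reagents that add atoms: none
Why: Selective acid methanolysis of the triethylsilyl ether in the presence of the much less labile tert-butyldimethylsilyl ethers frees the C8 hydroxyl needed as directing group in step 6.

Step 6
Reactants: 7 γ-hydroxy enone; 8 2-bromo-3,3-diethoxyprop-1-ene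
Product: 9 cyclohexanone (C1=O; 7β-(3,3-diethoxyprop-1-en-2-yl); 8β-OH; 9β-OTBS; 10β-OTBS, 10α-CH3)
Conditions: 8 (2.5 equiv), n-BuLi, Et2O, −78 °C; MgBr2·OEt2; then 7, THF, −78 → −30 °C; aq. NH4Cl
Reagents that add atoms: 2-bromo-3,3-diethoxyprop-1-ene (8), C=C(Br)C(OCC)OCC
Why: Alkoxide-directed (ligand-assisted) conjugate addition: the bromomagnesium alkoxide at C8 binds a second equivalent of the alkenylmagnesium reagent and delivers it intramolecularly to C7 on the β face, so the new stereocenter C7 becomes cis to the C8 oxygen and 1,2-addition is disfavoured.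

Step 7
Reactants: 9 hydroxy ketone; 10 tigloyl chloride, (E)-2-methylbut-2-enoyl chloride
Product: 11 8β-O-tiglate of 9
Conditions: 10 (3 equiv), DMAP, Et3N, CH2Cl2, 0 → 40 °C
Reagents that add atoms: tigloyl chloride (10), C/C=C(\C)C(Cl)=O
Why: DMAP-catalysed acylation of the only free hydroxyl (C8) with the (E)-acid chloride; the ester is placed before the enolate steps so that no protecting group is needed at C8.

Step 8
Reactants: 11 tiglate ketone; 12 (phenylselanyl)acetaldehyde
Product: 14 6α-vinyl ketone (6β-H, trans to the 7β side chain; otherwise as 11), via β-hydroxy selenide 13 (not isolated)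
Conditions: LiN(i-Pr)2 (1.05 equiv), THF, −78 °C; 12; then MeSO2Cl, Et3N, −78 → 0 °C
Reagents that add atoms: (phenylselanyl)acetaldehyde (12), O=CC[Se]c1ccccc1
Why: Kinetic lithium enolate aldol (C6 is the only enolisable position) with the vinyl-cation equivalent 12 from the α face, anti to the 7β side chain and the axial 8β and 10β oxygens, fixes C6 (6β-H, trans to C7); mesylation of the aldolate then triggers anti elimination of PhSe and OMs through a seleniranium ion to give the vinyl group regiospecifically (β-hydroxy selenide olefination).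

Step 9
Reactants: 14 α-vinyl ketone; 15 3-methylbut-3-en-2-one
Product: 16 tertiary aldol (1β-OH, 1α-CH2C(=O)C(CH3)=CH2; otherwise as 14)
Conditions: 15, LiN(i-Pr)2, THF, −78 °C; CeCl3; then 14, −78 °C; aq. NH4Cl
Reagents that add atoms: 3-methylbut-3-en-2-one (15), CC(=O)C(C)=C
Why: Aldol addition of the dichlorocerium enolate of 15 (its low basicity suppresses enolisation of the hindered α-vinyl ketone) by axial attack anti to the axial 10β-siloxy group (polar Felkin–Anh model), which should make the new carbinol C1 β-OH with the C2 chain α and therefore cis to the 6α-vinyl group.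

Step 10
Reactants: 16 aldol diene
Product: 17 cis-fused octalin enone (ring A = C1(β-OH)–C2H2–C3(=O)–C4(CH3)=C5H–C6(β-H); ring B as in 14)
Conditions: second-generation Hoveyda–Grubbs catalyst RuCl2(=CH-C6H4-2-O-i-Pr)(H2IMes) (5 mol %), toluene, 60 °C
Reagents that add atoms: none
Why: Ring-closing metathesis of the C6 vinyl group onto the 1,1-disubstituted enone olefin closes ring A as a 2-methylcyclohex-2-enone; C4=C5 is necessarily cis within the six-membered ring (the later Z geometry) and the neutral conditions spare the β-hydroxy ketone.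

Step 11
Reactants: 17 octalin enone
Product: 18 3β-alcohol of 17 (1β,3β-cis-diol)
Conditions: Et2BOMe, THF/MeOH, −78 °C; NaBH4; then MeOH (azeotrope)
Reagents that add atoms: none
Why: Narasaka–Prasad reduction: Et2BOMe ties the axial 1β-OH and the C3 carbonyl into a boron chelate and borohydride attacks from the face opposite the boron bridge, giving the 1,3-cis-diol, i.e. 3β-OH (3S), by 1,2-reduction.

Step 12
Reactants: 18 diol
Product: 19 3β-O-TBS ether of 18
Conditions: TBSCl, imidazole, DMF, rt
Reagents that add atoms: tert-butyldimethylsilyl chloride, CC(C)(C)[Si](C)(C)Cl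
Why: Silylation of the only secondary hydroxyl (C3) with TBSCl/imidazole; the tertiary C1 hydroxyl is too hindered to react.

Step 13
Reactants: 19 diethyl acetal
Product: 21 hydroxy acid (as 19 with 7β-C(=CH2)CO2H; free 1β-OH), via enal 20 (not isolated)
Conditions: PPTS (cat.), acetone/H2O, rt; then NaClO2, NaH2PO4, 2-methyl-2-butene, t-BuOH/H2O, 0 °C
Reagents that add atoms: water, O; sodium chlorite, [Na+].[O-]Cl=O
Why: Mild acid hydrolysis of the α,β-unsaturated diethyl acetal to the enal followed by Pinnick oxidation (chlorite with a hypochlorite scavenger) gives the 2-substituted acrylic acid without affecting the olefins, silyl ethers, tiglate or tertiary alcohol.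

Step 14
Reactants: 21 octalin hydroxy acid
Product: 22 3,9,10-tris-O-TBS ether of the target (ten-membered 1-ketone, 6α,12-lactone, 4Z)
Conditions: Pd(OCOCF3)2 (10 mol %), 1,4-benzoquinone (2 equiv), n-Bu4NCl (20 mol %), 2,6-lutidine (20 mol %), 4 Å MS, toluene, 50 °C
Reagents that add atoms: none
Why: Proposed new method: the divalent palladium alkoxide of the ring-fusion carbinol C1–OH should undergo retro-allylation (β-carbon elimination through a six-membered, boat-like transition state that transfers palladium to C4 of the endocyclic homoallylic olefin), cleaving the C1–C6 ring-fusion bond to give the C1 ketone of the ten-membered ring and an η3-allylpalladium over C4–C5–C6; the C12 carboxylate then attacks C6 on the face opposite palladium and benzoquinone re-oxidises zerovalent palladium. The closest known reaction types are the palladium-catalysed retro-allylation of tertiary homoallylic alcohols (allyl transfer to aryl halides) and the palladium/benzoquinone allylic acyloxylation and lactonisation through π-allylpalladium carboxylates; new is their combination on an endocyclic allyl unit, so that C–C instead of C–H cleavage generates the π-allyl. The γ-lactone closes by 5-exo attack of the carboxylate oxygen on the secondary allyl terminus (O–C6 bond), whereas the ten-membered carbocycle arises by ring expansion (fragmentation of the bicyclic C1–C6 bond), not by cyclisation. The only new stereocenter, C6, is controlled by C7 and the topology: palladium is delivered syn to the departing C1, the equatorial C7 side chain lies anti to the C1–C6 bond and so brings the carboxylate in anti to palladium, a net inversion at C6 that gives the 6α-O, 7β-C trans-lactone (6R). The selectivities needed are cleavage of C1–C6 rather than C1–C2 or C1–C10 (only the allylic bond can pass through the six-membered transition state), attack at C6 rather than at tertiary C4 (five- versus seven-membered lactone), outer-sphere rather than inner-sphere C–O bond formation (chloride additive) and retention of the Z geometry of C4=C5 (inherited from the cyclohexene, in which C3 stays cis to C6).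

Step 15
Reactants: 22 tris-TBS ether
Product: 23 CNP0106709.2 (target)
Conditions: HF·pyridine, pyridine, THF, 0 °C → rt
Reagents that add atoms: none
Why: Fluoride-mediated desilylation under buffered acidic conditions removes the three TBS ethers (C3, C9 and tertiary C10) while the base-sensitive α-methylene lactone, tiglate and β-hydroxy ketone are preserved.

**Compound list**

1 | (1S,2R)-3-methylcyclohexa-3,5-diene-1,2-diol (toluene cis-dihydrodiol; 8β-OH, 9β-OH) | CC1=CC=C[C@H](O)[C@@H]1O | starting material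
2 | (1R,6S)-2-methyl-6-(triethylsilyloxy)cyclohexa-2,4-dien-1-ol (8-O-TES, 9-OH free) | CC1=CC=C[C@H](O[Si](CC)(CC)CC)[C@@H]1O | intermediate
3 | cyclic osmate ester of 2 (OsO2 bridging the 10β- and 1β-oxygens; TMEDA on osmium; not isolated) | C[C@@]1(O2)[C@H](O[Os]2(=O)=O)C=C[C@H](O[Si](CC)(CC)CC)[C@@H]1O.CN(C)CCN(C)C | intermediate
4 | ring B ene-triol: C6=C7; 1β-OH; 10β-OH, 10α-CH3; 9β-OH; 8β-OTES | C[C@@]1(O)[C@H](O)C=C[C@H](O[Si](CC)(CC)CC)[C@@H]1O | intermediate
5 | ring B enone: C1=O, C6=C7; 10β-OH, 10α-CH3; 9β-OH; 8β-OTES | C[C@@]1(O)C(=O)C=C[C@H](O[Si](CC)(CC)CC)[C@@H]1O | intermediate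
6 | 9β,10β-bis-O-TBS ether of 5 | C[C@@]1(O[Si](C)(C)C(C)(C)C)C(=O)C=C[C@H](O[Si](CC)(CC)CC)[C@@H]1O[Si](C)(C)C(C)(C)C | intermediate
7 | γ-hydroxy enone: C1=O, C6=C7; 8β-OH; 9β-OTBS; 10β-OTBS, 10α-CH3 | C[C@@]1(O[Si](C)(C)C(C)(C)C)C(=O)C=C[C@H](O)[C@@H]1O[Si](C)(C)C(C)(C)C | intermediate
8 | 2-bromo-3,3-diethoxyprop-1-ene | C=C(Br)C(OCC)OCC | starting material
9 | cyclohexanone: C1=O; 7β-(3,3-diethoxyprop-1-en-2-yl); 8β-OH; 9β-OTBS; 10β-OTBS, 10α-CH3 | C[C@@]1(O[Si](C)(C)C(C)(C)C)C(=O)C[C@H](C(=C)C(OCC)OCC)[C@H](O)[C@@H]1O[Si](C)(C)C(C)(C)C | intermediate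
10 | tigloyl chloride, (E)-2-methylbut-2-enoyl chloride | C/C=C(\C)C(Cl)=O | starting material
11 | 8β-O-tiglate of 9 | C[C@@]1(O[Si](C)(C)C(C)(C)C)C(=O)C[C@H](C(=C)C(OCC)OCC)[C@H](OC(=O)/C(C)=C/C)[C@@H]1O[Si](C)(C)C(C)(C)C | intermediate
12 | (phenylselanyl)acetaldehyde | O=CC[Se]c1ccccc1 | starting material
13 | 6α-[1-hydroxy-2-(phenylselanyl)ethyl] derivative of 11 (6β-H; carbinol configuration not controlled; not isolated) | C[C@@]1(O[Si](C)(C)C(C)(C)C)C(=O)[C@@H](C(O)C[Se]c2ccccc2)[C@H](C(=C)C(OCC)OCC)[C@H](OC(=O)/C(C)=C/C)[C@@H]1O[Si](C)(C)C(C)(C)C | intermediate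
14 | 6α-vinyl ketone (6β-H, trans to the 7β side chain); otherwise as 11 | C[C@@]1(O[Si](C)(C)C(C)(C)C)C(=O)[C@@H](C=C)[C@H](C(=C)C(OCC)OCC)[C@H](OC(=O)/C(C)=C/C)[C@@H]1O[Si](C)(C)C(C)(C)C | intermediate
15 | 3-methylbut-3-en-2-one | CC(=O)C(C)=C | starting material
16 | tertiary aldol: 1β-OH, 1α-(3-methyl-2-oxobut-3-enyl); otherwise as 14 | C[C@@]1(O[Si](C)(C)C(C)(C)C)[C@@](O)(CC(=O)C(C)=C)[C@@H](C=C)[C@H](C(=C)C(OCC)OCC)[C@H](OC(=O)/C(C)=C/C)[C@@H]1O[Si](C)(C)C(C)(C)C | intermediate
17 | cis-fused octalin enone: 1β-OH, C3=O, C4(CH3)=C5, 6β-H; 7β-(3,3-diethoxyprop-1-en-2-yl); 8β-O-tiglate; 9β-OTBS; 10β-OTBS, 10α-CH3 | C[C@@]1(O[Si](C)(C)C(C)(C)C)[C@@]2(O)CC(=O)C(C)=C[C@H]2[C@H](C(=C)C(OCC)OCC)[C@H](OC(=O)/C(C)=C/C)[C@@H]1O[Si](C)(C)C(C)(C)C | intermediate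
18 | 3β-alcohol of 17 (1β,3β-cis-diol) | C[C@@]1(O[Si](C)(C)C(C)(C)C)[C@@]2(O)C[C@H](O)C(C)=C[C@H]2[C@H](C(=C)C(OCC)OCC)[C@H](OC(=O)/C(C)=C/C)[C@@H]1O[Si](C)(C)C(C)(C)C | intermediate
19 | 3β-O-TBS ether of 18 | C[C@@]1(O[Si](C)(C)C(C)(C)C)[C@@]2(O)C[C@H](O[Si](C)(C)C(C)(C)C)C(C)=C[C@H]2[C@H](C(=C)C(OCC)OCC)[C@H](OC(=O)/C(C)=C/C)[C@@H]1O[Si](C)(C)C(C)(C)C | intermediate
20 | enal: as 19 with 7β-C(=CH2)CHO (not isolated) | C[C@@]1(O[Si](C)(C)C(C)(C)C)[C@@]2(O)C[C@H](O[Si](C)(C)C(C)(C)C)C(C)=C[C@H]2[C@H](C(=C)C=O)[C@H](OC(=O)/C(C)=C/C)[C@@H]1O[Si](C)(C)C(C)(C)C | intermediate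
21 | hydroxy acid: as 19 with 7β-C(=CH2)CO2H; free 1β-OH | C[C@@]1(O[Si](C)(C)C(C)(C)C)[C@@]2(O)C[C@H](O[Si](C)(C)C(C)(C)C)C(C)=C[C@H]2[C@H](C(=C)C(=O)O)[C@H](OC(=O)/C(C)=C/C)[C@@H]1O[Si](C)(C)C(C)(C)C | intermediate
22 | 3,9,10-tris-O-TBS ether of the target | C=C1C(=O)O[C@@H]2/C=C(/C)[C@@H](O[Si](C)(C)C(C)(C)C)CC(=O)[C@@](C)(O[Si](C)(C)C(C)(C)C)[C@@H](O[Si](C)(C)C(C)(C)C)[C@@H](OC(=O)/C(C)=C/C)[C@@H]12 | intermediate
23 | CNP0106709.2: (3S,6R,7S,8S,9S,10S)-3,9,10-trihydroxy-1-oxo-8-tigloyloxygermacra-4Z,11(13)-dien-6,12-olide | C=C1C(=O)O[C@@H]2/C=C(/C)[C@@H](O)CC(=O)[C@@](C)(O)[C@@H](O)[C@@H](OC(=O)/C(C)=C/C)[C@@H]12 | target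

**Totals and risks**

Total step count: 15. Longest linear sequence: 15 steps (1 → 23).

Steps most likely to fail:

1. Step 14 (proposed new method). The palladium alkoxide may not undergo β-carbon elimination (no fragmentation), or the π-allyl may collapse by inner-sphere C–O coupling (C6 epimer) or by β-hydride loss to a diene. Fallback with known chemistry, from 21 back to 22: 21 is treated with PhI(OAc)2 and I2 in CH2Cl2 under visible light. Photolysis of the tertiary hypoiodite gives the alkoxy radical, β-scission of the C1–C6 bond gives the ten-membered ketone and an allylic radical, and iodine transfer gives the ten-membered 6-iodo keto acid F1. Ag2CO3 in MeCN then ionises the allylic iodide, and 5-exo capture of the allyl cation by the carboxylic acid at C6 closes the trans-lactone 22.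

2. Step 6. The alkoxide-directed delivery may lose facial control, or 1,2-addition to the ketone may compete. Fallback, from 6 back to 9: the cuprate LiCu[C(=CH2)CH(OEt)2]2 (from 8, n-BuLi and CuBr·SMe2) with Me3SiCl is added to the silyl-protected enone 6; addition anti to the C8 siloxy group gives the 7α-epimeric ketone as its 8-O-TES ether F2. PPTS in MeOH frees the 7α-epimeric alcohol F3, and Dess–Martin periodinane gives the 1,8-diketone with 7α side chain F4. DBU equilibrates C7 (now α to a ketone) to the all-equatorial 1,8-diketone with 7β side chain F5. LiBH(s-Bu)3 then reduces the C8 ketone from the equatorial direction to the axial 8β-alcohol, which is 9.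

3. Step 9. Proton transfer (enolisation of the hindered α-vinyl ketone) or retro-aldol cleavage may win over carbonyl addition. Fallback, from 14 back to 16: 15 is converted with Me3SiOTf and Et3N into 2-(trimethylsilyloxy)-3-methylbuta-1,3-diene F6, which N-bromosuccinimide turns into 1-bromo-3-methylbut-3-en-2-one F7. F7 and 14 are then treated with SmI2 in THF at −78 °C (samarium Reformatsky reaction); the neutral samarium enolate adds to hindered, enolisable ketones and gives 16.

Further compounds
F1 | step 14 | ten-membered 6-iodo keto acid (C1=O, 4Z, C6–I of uncontrolled configuration, 7-C(=CH2)CO2H, silyl ethers and tiglate as in 21) | OC(=O)C(=C)[C@H]1C(I)/C=C(/C)[C@@H](O[Si](C)(C)C(C)(C)C)CC(=O)[C@@](C)(O[Si](C)(C)C(C)(C)C)[C@@H](O[Si](C)(C)C(C)(C)C)[C@H]1OC(=O)/C(C)=C/C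
F2 | step 6 | 7α-epimer of 9 as its 8-O-TES ether | C[C@@]1(O[Si](C)(C)C(C)(C)C)C(=O)C[C@@H](C(=C)C(OCC)OCC)[C@H](O[Si](CC)(CC)CC)[C@@H]1O[Si](C)(C)C(C)(C)C
F3 | step 6 | 7α-epimer of 9 (8β-OH) | C[C@@]1(O[Si](C)(C)C(C)(C)C)C(=O)C[C@@H](C(=C)C(OCC)OCC)[C@H](O)[C@@H]1O[Si](C)(C)C(C)(C)C
F4 | step 6 | 1,8-diketone with 7α side chain | C[C@@]1(O[Si](C)(C)C(C)(C)C)C(=O)C[C@@H](C(=C)C(OCC)OCC)C(=O)[C@@H]1O[Si](C)(C)C(C)(C)C
F5 | step 6 | 1,8-diketone with 7β side chain | C[C@@]1(O[Si](C)(C)C(C)(C)C)C(=O)C[C@H](C(=C)C(OCC)OCC)C(=O)[C@@H]1O[Si](C)(C)C(C)(C)C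
F6 | step 9 | 2-(trimethylsilyloxy)-3-methylbuta-1,3-diene | C=C(C)C(=C)O[Si](C)(C)C
F7 | step 9 | 1-bromo-3-methylbut-3-en-2-one | C=C(C)C(=O)CBr
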